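**Plan**

- Retrosynthesis cuts, in this order: (i) the C5–C(Me)= bond between the γ-lactone and the C12 dienyl arm; (ii) the C(Me)–CH bond inside the C3 diene, which leaves a propynyl group on C3; (iii) the C3–C4 bond and the aldol bond of the ketone arm.
- Enabling feature: C5 is the O-bearing γ-carbon of the ring O1–C2(=O)–C3–C4–C5, i.e. the acetal-level carbon of a γ-oxo acid ring tautomer. The lactone can therefore exist before its C5 substituent and carry Br at C5 next to the C4 methyl. Both (E)-C(Me)=CH units are the mark of syn-hydrometalation of a MeC≡C group.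
- Forward: propanal + nitroenyne (Michael) gives C3/C4; nitro→CO2H and ring closure give the 5-hydroxy lactone, then the C5 bromide. Ni-catalysed stereoconvergent alkenylation with the dienylzirconocene from the C12 enyne joins the halves. Hydroboration/Suzuki coupling of the C3 propynyl group with the aldol-derived vinyl iodide and desilylation finish.
- Stereochemistry: C3/C4 from the (R)-diarylprolinol silyl ether catalyst (syn adduct = 3,4-trans lactone). C5 from the C4 methyl on the ring, with both bromide epimers converging. Carbinol/α-methyl of the ketone arm from an Evans syn-aldol, and the butyl-bearing centre from an Evans hydroxymethylation (both with the (R)-benzyl auxiliary). Alkene geometries from Takai olefination and two syn-hydrometalations.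

Key step: step 18

Remark: lactone numbering is O1, C2 (C=O), C3, C4, C5; 31 and 32 are used as C5-epimer mixtures on purpose, and 13 is taken as a purchasable building block.

**Route**

Step 1
Reactants: 1 (4R)-4-benzyl-1,3-oxazolidin-2-one; 2 hexanoyl chloride
Product: 4 (4R)-4-benzyl-3-hexanoyl-1,3-oxazolidin-2-one, via lithium oxazolidinide 3 (not isolated)
Conditions: n-BuLi, THF, −78 °C; then 2, −78 → 0 °C
Reagents that add atoms: none
Why: N-acylation of the lithiated auxiliary with an acid chloride is a standard imide synthesis and forms no stereocentre.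

Step 2
Reactants: 4
Product: 6 (4R)-4-benzyl-3-[(2S)-2-(hydroxymethyl)hexanoyl]-1,3-oxazolidin-2-one, via titanium enolate 5 (not isolated)
Conditions: TiCl4, i-Pr2NEt, CH2Cl2, 0 °C; then 1,3,5-trioxane, TiCl4, 0 °C
Reagents that add atoms: 1,3,5-trioxane, C1OCOCO1
Why: Evans titanium-enolate hydroxymethylation, in which the chelated (Z)-enolate is attacked by the activated formaldehyde equivalent on the face opposite the benzyl group, setting C2 as (S).

Step 3
Reactants: 6
Product: 7 (4R)-4-benzyl-3-[(2S)-2-({[tert-butyl(dimethyl)silyl]oxy}methyl)hexanoyl]-1,3-oxazolidin-2-one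
Conditions: TBSCl, imidazole, DMF, rt
Reagents that add atoms: tert-butyldimethylsilyl chloride, CC(C)(C)[Si](C)(C)Cl
Why: Routine silylation of the primary alcohol, which leaves the imide and its α-centre untouched.

Step 4
Reactants: 7
Product: 8 (2R)-2-({[tert-butyl(dimethyl)silyl]oxy}methyl)hexan-1-ol
Conditions: LiBH4, MeOH (1 equiv), THF, 0 °C
Reagents that add atoms: none
Why: Reductive auxiliary cleavage with LiBH4 should give the primary alcohol chemoselectively without erosion of the α-centre.

Step 5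
Reactants: 8
Product: 9 (2S)-2-({[tert-butyl(dimethyl)silyl]oxy}methyl)hexanal
Conditions: Dess–Martin periodinane, NaHCO3, CH2Cl2, 0 °C → rt; used at once
Reagents that add atoms: none
Why: Buffered Dess–Martin oxidation should give the α-branched aldehyde without epimerisation or β-elimination of the silyloxy group.

Step 6
Reactants: 9
Product: 10 tert-butyl{[(2R,3E)-2-butyl-4-iodobut-3-en-1-yl]oxy}dimethylsilane
Conditions: CrCl2, CHI3, THF–dioxane, 0 °C → rt
Reagents that add atoms: iodoform, IC(I)I
Why: Takai olefination is non-basic, so the allylic stereocentre should survive, and the E geometry follows from anti elimination of the gem-dichromium adduct.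

Step 7
Reactants: 10; 11 propyne
Product: 12 tert-butyl{[(2R,3E)-2-butylhept-3-en-5-yn-1-yl]oxy}dimethylsilane
Conditions: Pd(PPh3)2Cl2 (5 mol %), CuI (10 mol %), Et3N, THF, 0 °C → rt
Reagents that add atoms: none
Why: Sonogashira coupling of the (E)-vinyl iodide proceeds with retention of alkene geometry and should give the methyl-capped enyne.

Step 8
Reactants: 13 (2E)-3-iodoprop-2-en-1-ol
Product: 14 (2E)-3-iodoprop-2-enal
Conditions: MnO2, CH2Cl2, rt, dark; filtered solution used directly
Reagents that add atoms: none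
Why: MnO2 oxidises the allylic alcohol selectively and leaves the vinyl iodide and its geometry intact.

Step 9
Reactants: 15 (4R)-4-benzyl-3-propanoyl-1,3-oxazolidin-2-one; 14
Product: 17 (4R)-4-benzyl-3-[(2R,3R,4E)-3-hydroxy-5-iodo-2-methylpent-4-enoyl]-1,3-oxazolidin-2-one, via boron enolate 16 (not isolated)
Conditions: Bu2BOTf, Et3N, CH2Cl2, −78 → 0 °C; 14, −78 → 0 °C; pH 7 buffer, MeOH, H2O2
Reagents that add atoms: none
Why: Evans syn-aldol reaction, in which the (Z)-boron enolate reacts through a closed chair transition state on the face opposite the benzyl group to give the (2R,3R) syn adduct.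

Step 10
Reactants: 17
Product: 18 (2R,3R,4E)-3-hydroxy-5-iodo-N-methoxy-N,2-dimethylpent-4-enamide
Conditions: MeNHOMe·HCl, AlMe3, CH2Cl2, −20 → 0 °C
Reagents that add atoms: N,O-dimethylhydroxylamine hydrochloride, CNOC.Cl
Why: Aluminium-amide transamidation to the Weinreb amide is assisted by the free β-hydroxyl and should remove the auxiliary without epimerisation.

Step 11
Reactants: 18
Product: 19 (2R,3R,4E)-3-{[tert-butyl(dimethyl)silyl]oxy}-5-iodo-N-methoxy-N,2-dimethylpent-4-enamide
Conditions: TBSOTf, 2,6-lutidine, CH2Cl2, −78 °C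
Reagents that add atoms: tert-butyldimethylsilyl trifluoromethanesulfonate, CC(C)(C)[Si](C)(C)OS(=O)(=O)C(F)(F)F
Why: The silyl triflate with a hindered base silylates the secondary allylic alcohol at low temperature.

Step 12
Reactants: 19
Product: 20 (3R,4R,5E)-4-{[tert-butyl(dimethyl)silyl]oxy}-6-iodo-3-methylhex-5-en-2-one
Conditions: MeMgBr, THF, 0 °C
Reagents that add atoms: methylmagnesium bromide, C[Mg]Br
Why: Grignard addition to the Weinreb amide stops at the chelated tetrahedral intermediate and should give the methyl ketone on work-up with the α-centre and vinyl iodide intact.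

Step 13
Reactants: 21 but-2-yn-1-ol
Product: 22 but-2-ynal
Conditions: MnO2, CH2Cl2, rt; filtered solution used directly
Reagents that add atoms: none
Why: MnO2 oxidises the propargylic alcohol to the volatile ynal, which is handled in solution.

Step 14
Reactants: 22; 23 nitromethane
Product: 26 (1E)-1-nitropent-1-en-3-yne, via nitro alcohol 24 (not isolated), via nitro mesylate 25 (not isolated)
Conditions: t-BuOK (cat.), THF/t-BuOH, 0 °C; then MsCl, Et3N, CH2Cl2, −20 → 0 °C
Reagents that add atoms: none
Why: Henry addition followed by mesylation and E1cB elimination should give the thermodynamically preferred (E)-nitroenyne.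

Step 15
Reactants: 26; 27 propanal
Product: 29 (4R,5S)-6,6-dimethoxy-5-methyl-4-(nitromethyl)hex-2-yne, via nitro aldehyde 28 (not isolated)
Conditions: (R)-α,α-diphenylprolinol trimethylsilyl ether (10 mol %), CHCl3, 0 °C; then HC(OMe)3, p-TsOH (cat.), MeOH, rt
Reagents that add atoms: trimethyl orthoformate, COC(OC)OC
Why: Enamine-catalysed Michael addition of propanal to the nitroenyne (1,4-mode) should give the syn (2S,3R) adduct by attack of the anti-(E)-enamine on its unshielded face, and in-situ acetalisation protects the epimerisable aldehyde.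

Step 16
Reactants: 29
Product: 31 (3R,4S)-5-hydroxy-4-methyl-3-(prop-1-yn-1-yl)oxolan-2-one (C5 epimers), via acid acetal 30 (not isolated)
Conditions: NaNO2, AcOH, DMSO, 35 °C; then 1 M HCl, THF, 40 °C
Reagents that add atoms: sodium nitrite, [Na+].[O-]N=O; water, O
Why: Nitrosative oxidation of the primary nitroalkane (via nitrolic acid and nitrile oxide) gives the carboxylic acid, and acetal hydrolysis lets the aldehyde-acid close to the 5-hydroxy lactone, whose C5 configuration need not be controlled.

Step 17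
Reactants: 31
Product: 32 (3R,4S)-5-bromo-4-methyl-3-(prop-1-yn-1-yl)oxolan-2-one (C5 epimers)
Conditions: 1-bromo-N,N,2-trimethylprop-1-en-1-amine, CH2Cl2, 0 °C; evaporated and used crude
Reagents that add atoms: 1-bromo-N,N,2-trimethylprop-1-en-1-amine, CC(C)=C(Br)N(C)C
Why: The α-bromoenamine reagent converts the carboxyl/lactol function under neutral conditions into the ring-closed α-bromoalkyl ester (acyl bromide adding to the γ-aldehyde), and either C5 epimer serves in the next step.

Step 18
Reactants: 32; 12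
Product: 34 (3R,4S,5S)-5-[(2E,4E,6R)-6-({[tert-butyl(dimethyl)silyl]oxy}methyl)deca-2,4-dien-2-yl]-4-methyl-3-(prop-1-yn-1-yl)oxolan-2-one, via dienylzirconocene 33 (not isolated)
Conditions: 12 (1.3 equiv), Cp2Zr(H)Cl (1.25 equiv), THF, rt; then 32, NiCl2·glyme (10 mol %), 4,4′-di-tert-butyl-2,2′-bipyridine (12 mol %), DME–THF, 0 °C → rt
Reagents that add atoms: none
Why: Proposed new method: syn-hydrozirconation of the methyl-capped enyne 12 places Zr on the methyl-bearing alkyne carbon and fixes the (E)-trisubstituted alkene; Zr-to-Ni transmetalation gives an alkenyl–nickel species, halogen abstraction from 32 gives a planar α-acyloxy radical at C5 inside the lactone ring, and radical capture followed by C(sp3)–C(sp2) reductive elimination forms the C5–C(Me)= bond. The closest known reaction types are the Ni-catalysed stereoconvergent Negishi-type coupling of alkenylzirconocenes with racemic α-bromo ketones and the Ni-catalysed Negishi coupling of glycosyl bromides, where ring substituents set the new centre; the γ-bromo-γ-lactone of a γ-oxo acid has not been used as the electrophile. No ring is closed, because the γ-lactone is already in place and acts as the stereocontrol element. C5 is the only new stereocentre and is set by the C4 methyl group, which should send the alkenyl–nickel to the ring face anti to it (4,5-trans), while the slim propynyl group at C3 on that face offers little hindrance, so both C5 epimers of 32 should converge on (5S). The step needs regioselective hydrozirconation (methyl versus alkenyl size, with Cp2Zr(H)Cl as the limiting reagent so that the propynyl group of 32 is not touched), radical capture faster than β-hydride elimination (bipyridine ligand), and 4,5-trans facial selectivity (secured by the ring).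

Step 19
Reactants: 34; 20
Product: 36 (3S,4S,5S)-3-[(1E,3E,5S,6R)-5-{[tert-butyl(dimethyl)silyl]oxy}-2,6-dimethyl-7-oxoocta-1,3-dien-1-yl]-5-[(2E,4E,6R)-6-({[tert-butyl(dimethyl)silyl]oxy}methyl)deca-2,4-dien-2-yl]-4-methyloxolan-2-one, via alkenylborane 35 (not isolated)
Conditions: BH3·SMe2, cyclohexene, THF, 0 °C (gives Cy2BH); 34, 0 °C → rt; then 20, Pd(dppf)Cl2 (5 mol %), AsPh3, aq. K3PO4, DMF, rt
Reagents that add atoms: none
Why: Syn-hydroboration with bulky dicyclohexylborane should place boron on the less hindered methyl-bearing alkyne carbon (the alkyne reacts before the hindered conjugated diene), and Suzuki–Miyaura coupling with the (E)-vinyl iodide proceeds with retention at both partners to give the (1E,3E)-diene.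

Step 20
Reactants: 36
Product: 37 (3S,4S,5S)-3-[(1E,3E,5S,6R)-5-hydroxy-2,6-dimethyl-7-oxoocta-1,3-dien-1-yl]-5-[(2E,4E,6R)-6-(hydroxymethyl)deca-2,4-dien-2-yl]-4-methyloxolan-2-one
Conditions: HF·pyridine, pyridine, THF, 0 °C → rt
Reagents that add atoms: none
Why: Buffered HF·pyridine cleaves both silyl ethers without base, which should avoid retro-aldol cleavage of the β-hydroxy ketone and epimerisation at C3.

**Compound list**

1 | (4R)-4-benzyl-1,3-oxazolidin-2-one | O=C1N[C@H](Cc2ccccc2)CO1 | starting material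
2 | hexanoyl chloride | CCCCCC(=O)Cl | starting material
3 | lithium (4R)-4-benzyl-2-oxo-1,3-oxazolidin-3-ide | [Li+].O=C1[N-][C@H](Cc2ccccc2)CO1 | intermediate
4 | (4R)-4-benzyl-3-hexanoyl-1,3-oxazolidin-2-one | CCCCCC(=O)N1[C@H](Cc2ccccc2)COC1=O | intermediate
5 | trichlorotitanium (Z)-enolate of 4 | CCCC/C=C(\O[Ti](Cl)(Cl)Cl)N1[C@H](Cc2ccccc2)COC1=O | intermediate
6 | (4R)-4-benzyl-3-[(2S)-2-(hydroxymethyl)hexanoyl]-1,3-oxazolidin-2-one | CCCC[C@H](C(=O)N1[C@H](Cc2ccccc2)COC1=O)CO | intermediate
7 | (4R)-4-benzyl-3-[(2S)-2-({[tert-butyl(dimethyl)silyl]oxy}methyl)hexanoyl]-1,3-oxazolidin-2-one | CCCC[C@H](C(=O)N1[C@H](Cc2ccccc2)COC1=O)CO[Si](C)(C)C(C)(C)C | intermediate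
8 | (2R)-2-({[tert-butyl(dimethyl)silyl]oxy}methyl)hexan-1-ol | CCCC[C@H](CO)CO[Si](C)(C)C(C)(C)C | intermediate
9 | (2S)-2-({[tert-butyl(dimethyl)silyl]oxy}methyl)hexanal | CCCC[C@H](C=O)CO[Si](C)(C)C(C)(C)C | intermediate
10 | tert-butyl{[(2R,3E)-2-butyl-4-iodobut-3-en-1-yl]oxy}dimethylsilane | CCCC[C@H](/C=C/I)CO[Si](C)(C)C(C)(C)C | intermediate
11 | propyne | CC#C | starting material
12 | tert-butyl{[(2R,3E)-2-butylhept-3-en-5-yn-1-yl]oxy}dimethylsilane | CCCC[C@H](/C=C/C#CC)CO[Si](C)(C)C(C)(C)C | intermediate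
13 | (2E)-3-iodoprop-2-en-1-ol | OC/C=C/I | starting material
14 | (2E)-3-iodoprop-2-enal | O=C/C=C/I | intermediate
15 | (4R)-4-benzyl-3-propanoyl-1,3-oxazolidin-2-one | CCC(=O)N1[C@H](Cc2ccccc2)COC1=O | starting material
16 | dibutylboron (Z)-enolate of 15 | C/C=C(\OB(CCCC)CCCC)N1[C@H](Cc2ccccc2)COC1=O | intermediate
17 | (4R)-4-benzyl-3-[(2R,3R,4E)-3-hydroxy-5-iodo-2-methylpent-4-enoyl]-1,3-oxazolidin-2-one | I/C=C/[C@H](O)[C@@H](C)C(=O)N1[C@H](Cc2ccccc2)COC1=O | intermediate
18 | (2R,3R,4E)-3-hydroxy-5-iodo-N-methoxy-N,2-dimethylpent-4-enamide | I/C=C/[C@H](O)[C@@H](C)C(=O)N(C)OC | intermediate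
19 | (2R,3R,4E)-3-{[tert-butyl(dimethyl)silyl]oxy}-5-iodo-N-methoxy-N,2-dimethylpent-4-enamide | I/C=C/[C@H](O[Si](C)(C)C(C)(C)C)[C@@H](C)C(=O)N(C)OC | intermediate
20 | (3R,4R,5E)-4-{[tert-butyl(dimethyl)silyl]oxy}-6-iodo-3-methylhex-5-en-2-one | I/C=C/[C@H](O[Si](C)(C)C(C)(C)C)[C@@H](C)C(C)=O | intermediate
21 | but-2-yn-1-ol | CC#CCO | starting material
22 | but-2-ynal | CC#CC=O | intermediate
23 | nitromethane | C[N+](=O)[O-] | starting material
24 | 1-nitropent-3-yn-2-ol (racemic) | CC#CC(O)C[N+](=O)[O-] | intermediate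
25 | 1-nitropent-3-yn-2-yl methanesulfonate (racemic) | CC#CC(OS(C)(=O)=O)C[N+](=O)[O-] | intermediate
26 | (1E)-1-nitropent-1-en-3-yne | CC#C/C=C/[N+](=O)[O-] | intermediate
27 | propanal | CCC=O | starting material
28 | (2S,3R)-2-methyl-3-(nitromethyl)hex-4-ynal | O=C[C@@H](C)[C@H](C#CC)C[N+](=O)[O-] | intermediate
29 | (4R,5S)-6,6-dimethoxy-5-methyl-4-(nitromethyl)hex-2-yne | COC(OC)[C@@H](C)[C@H](C#CC)C[N+](=O)[O-] | intermediate
30 | (2R)-2-[(2S)-1,1-dimethoxypropan-2-yl]pent-3-ynoic acid | COC(OC)[C@@H](C)[C@H](C#CC)C(=O)O | intermediate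
31 | (3R,4S)-5-hydroxy-4-methyl-3-(prop-1-yn-1-yl)oxolan-2-one, both C5 epimers | OC1OC(=O)[C@@H](C#CC)[C@@H]1C | intermediate
32 | (3R,4S)-5-bromo-4-methyl-3-(prop-1-yn-1-yl)oxolan-2-one, both C5 epimers | BrC1OC(=O)[C@@H](C#CC)[C@@H]1C | intermediate
33 | chlorobis(cyclopentadienyl)[(2E,4E,6R)-6-({[tert-butyl(dimethyl)silyl]oxy}methyl)deca-2,4-dien-2-yl]zirconium | CCCC[C@H](/C=C/C=C(\C)[Zr+2]Cl)CO[Si](C)(C)C(C)(C)C.[cH-]1cccc1.[cH-]1cccc1 | intermediate
34 | (3R,4S,5S)-5-[(2E,4E,6R)-6-({[tert-butyl(dimethyl)silyl]oxy}methyl)deca-2,4-dien-2-yl]-4-methyl-3-(prop-1-yn-1-yl)oxolan-2-one | CCCC[C@H](/C=C/C=C(\C)[C@H]1OC(=O)[C@@H](C#CC)[C@@H]1C)CO[Si](C)(C)C(C)(C)C | intermediate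
35 | alkenyl(dicyclohexyl)borane from syn addition of Cy2B–H to the alkyne of 34 (boron on the methyl-bearing carbon, trans to the ring; ring centres as in 36) | CCCC[C@H](/C=C/C=C(\C)[C@H]1OC(=O)[C@@H](/C=C(C)/B(C2CCCCC2)C2CCCCC2)[C@@H]1C)CO[Si](C)(C)C(C)(C)C | intermediate
36 | (3S,4S,5S)-3-[(1E,3E,5S,6R)-5-{[tert-butyl(dimethyl)silyl]oxy}-2,6-dimethyl-7-oxoocta-1,3-dien-1-yl]-5-[(2E,4E,6R)-6-({[tert-butyl(dimethyl)silyl]oxy}methyl)deca-2,4-dien-2-yl]-4-methyloxolan-2-one | CCCC[C@H](/C=C/C=C(\C)[C@H]1OC(=O)[C@@H](/C=C(C)/C=C/[C@H](O[Si](C)(C)C(C)(C)C)[C@@H](C)C(C)=O)[C@@H]1C)CO[Si](C)(C)C(C)(C)C | intermediate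
37 | (3S,4S,5S)-3-[(1E,3E,5S,6R)-5-hydroxy-2,6-dimethyl-7-oxoocta-1,3-dien-1-yl]-5-[(2E,4E,6R)-6-(hydroxymethyl)deca-2,4-dien-2-yl]-4-methyloxolan-2-one | CCCC[C@H](/C=C/C=C(\C)[C@H]1OC(=O)[C@@H](/C=C(C)/C=C/[C@H](O)[C@@H](C)C(C)=O)[C@@H]1C)CO | target

**Count and risks**

Total steps: 20. Longest linear sequence: 10 steps (steps 1–7, then 18, 19, 20).

Steps most likely to fail:

1. Step 18 (Proposed new method). What may go wrong: slow halogen abstraction or transmetalation with protodemetalation of 33; loss of HBr or β-hydride elimination at C5 towards a butenolide; imperfect regiocontrol in the hydrozirconation; weak facial discrimination at the C5 radical; nickel insertion into the newly formed dienylic C5–O bond. Fallback by known chemistry, setting out from 31 and 12 and returning at 34 (it also bypasses step 17): TMSCHN2 in toluene/MeOH should trap the open form of 31 as methyl (2R)-2-[(2S)-1-oxopropan-2-yl]pent-3-ynoate F1. Zirconocene 33, made from 12 as before, is transmetalated with Me2Zn to methyl[(2E,4E,6R)-6-({[tert-butyl(dimethyl)silyl]oxy}methyl)deca-2,4-dien-2-yl]zinc F2. F2 is added to F1 in the presence of (+)-MIB, the ligand enantiomer expected to deliver the alkenyl group to the Re face of the aldehyde against the Felkin preference (catalytic asymmetric alkenylzinc addition). This gives methyl (2R)-2-[(2S,3S,4E,6E,8R)-8-({[tert-butyl(dimethyl)silyl]oxy}methyl)-3-hydroxy-4-methyldodeca-4,6-dien-2-yl]pent-3-ynoate F3, which should lactonise on work-up (PPTS) to 34; the 5-epi lactone would be removed by chromatography.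

2. Step 19. What may go wrong: base-mediated epimerisation or double-bond migration at C3, or lactone opening, during transmetalation; Pd(0) ionisation of the dienylic C5–O bond; incomplete regio- or chemoselectivity of the hydroboration. Fallback, setting out from 34 and returning at 36: Pd-catalysed syn-hydrostannation (Bu3SnH, PdCl2(PPh3)2, THF) to (3R,4S,5S)-5-[(2E,4E,6R)-6-({[tert-butyl(dimethyl)silyl]oxy}methyl)deca-2,4-dien-2-yl]-4-methyl-3-[(1E)-2-(tributylstannyl)prop-1-en-1-yl]oxolan-2-one F4, then base-free Stille coupling with 20 (Pd2(dba)3, AsPh3, CuTC, NMP, rt) to 36.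

3. Step 20. What may go wrong: ionisation and dehydration of the dienylic β-hydroxy ketone to a trienone, or retro-aldol cleavage, during the long fluoride exposure that the secondary silyl ether needs. Fallback, setting out from 20 and 35 and returning at 37: the slow desilylation is moved to the small fragment, where 20 with HF·pyridine in MeCN should give (3R,4R,5E)-4-hydroxy-6-iodo-3-methylhex-5-en-2-one F5. Suzuki coupling of F5 with 35 under the conditions of step 19 gives (3S,4S,5S)-5-[(2E,4E,6R)-6-({[tert-butyl(dimethyl)silyl]oxy}methyl)deca-2,4-dien-2-yl]-3-[(1E,3E,5S,6R)-5-hydroxy-2,6-dimethyl-7-oxoocta-1,3-dien-1-yl]-4-methyloxolan-2-one F6. Only the primary silyl ether of F6 then remains, and a brief treatment with HF·pyridine/pyridine at 0 °C should give 37.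

Further compounds
F1 | step 18 | methyl (2R)-2-[(2S)-1-oxopropan-2-yl]pent-3-ynoate | COC(=O)[C@@H](C#CC)[C@H](C)C=O
F2 | step 18 | methyl[(2E,4E,6R)-6-({[tert-butyl(dimethyl)silyl]oxy}methyl)deca-2,4-dien-2-yl]zinc | CCCC[C@H](/C=C/C=C(\C)[Zn]C)CO[Si](C)(C)C(C)(C)C
F3 | step 18 | methyl (2R)-2-[(2S,3S,4E,6E,8R)-8-({[tert-butyl(dimethyl)silyl]oxy}methyl)-3-hydroxy-4-methyldodeca-4,6-dien-2-yl]pent-3-ynoate | CCCC[C@H](/C=C/C=C(\C)[C@@H](O)[C@@H](C)[C@H](C#CC)C(=O)OC)CO[Si](C)(C)C(C)(C)C
F4 | step 19 | (3R,4S,5S)-5-[(2E,4E,6R)-6-({[tert-butyl(dimethyl)silyl]oxy}methyl)deca-2,4-dien-2-yl]-4-methyl-3-[(1E)-2-(tributylstannyl)prop-1-en-1-yl]oxolan-2-one | CCCC[C@H](/C=C/C=C(\C)[C@H]1OC(=O)[C@@H](/C=C(C)/[Sn](CCCC)(CCCC)CCCC)[C@@H]1C)CO[Si](C)(C)C(C)(C)C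
F5 | step 20 | (3R,4R,5E)-4-hydroxy-6-iodo-3-methylhex-5-en-2-one | I/C=C/[C@H](O)[C@@H](C)C(C)=O
F6 | step 20 | (3S,4S,5S)-5-[(2E,4E,6R)-6-({[tert-butyl(dimethyl)silyl]oxy}methyl)deca-2,4-dien-2-yl]-3-[(1E,3E,5S,6R)-5-hydroxy-2,6-dimethyl-7-oxoocta-1,3-dien-1-yl]-4-methyloxolan-2-one | CCCC[C@H](/C=C/C=C(\C)[C@H]1OC(=O)[C@@H](/C=C(C)/C=C/[C@H](O)[C@@H](C)C(C)=O)[C@@H]1C)CO[Si](C)(C)C(C)(C)C
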